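(The data were computed for an exercise, and the scatter is random.)

The trap in these peaks is to expect that more partner hands the flask to target: from 2.5 equiv to 3.8 equiv, target at 6.00 h reads 11.4%, then 17.7%, but side product B still stands higher at 49.2%, then 45.9%.

the same everywhere: starting material 0.050 M

| charge | partner | remark | time |
|---|---|---|---|
| south-west | 2.5 equiv | run made earlier |  |
| south-east | 3.8 equiv | run made earlier |  |
| flask | 5.00 equiv |  | 6.0 h |

| run | time / h | target / % | side product A / % | side product B / % | starting material / % |
|---|---|---|---|---|---|
| south-west | 0.417 | 3.6 | 4.0 | 13.6 | 77.3 |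
| south-west | 1.33 | 6.2 | 13.5 | 29.1 | 52.6 |
| south-west | 2.00 | 8.1 | 15.3 | 37.5 | 40.0 |
| south-west | 3.00 | 11.2 | 18.9 | 43.7 | 30.0 |
| south-west | 5.00 | 13.3 | 24.0 | 44.3 | 17.3 |
| south-west | 6.00 | 11.4 | 25.5 | 49.2 | 15.8 |
| south-east | 0.500 | 5.3 | 4.7 | 16.7 | 76.1 |
| south-east | 0.833 | 6.1 | 7.1 | 24.1 | 62.2 |
| south-east | 1.33 | 10.0 | 11.6 | 30.4 | 51.0 |
| south-east | 2.00 | 12.9 | 15.6 | 35.3 | 38.5 |
| south-east | 4.00 | 15.6 | 20.8 | 42.1 | 19.1 |
| south-east | 6.00 | 17.7 | 22.4 | 45.9 | 13.7 |

(readings scatter by 1 percentage point)

- percent here means starting material units held: one side product B counts as two
- the numbers in the tables scatter with a standard deviation of 1 percentage point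

1. the species in which most of what was charged as starting material, at 6.0 h sits (starting material / side product A / side product B / target)
2. the largest share itself, whichever of these holds it, in percent of the starting material charged

I watch two rates. I assume that starting material makes target at a rate proportional to itself and to partner (pseudo-first-order while partner stands in excess), and side product A at a rate proportional to itself. Starting material cancels in their ratio, so I take r, target over side product A. The readings of the two runs at 6.00 h give 3.58 L mol⁻¹ and 4.16 L mol⁻¹, so I freeze 3.87 L mol⁻¹ as g, the selectivity factor, r per partner concentration charged, read at that time. This flask then has r = 0.967 at 6.0 h. Side product B over side product A does not lose starting material from its ratio, but both runs and this flask start from 0.050 M; the runs read 1.93 and 2.05, so for this flask I freeze 1.99. Taking starting material in this flask near the south-east reading of 13.7%, my balance gives side product B 43.4%, ahead of side product A at 21.8% and target at 21.1%.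

The forecast says side product B, 43% (40% to 46%), holding that “Target scales with equivalents”.

The flask gives side product B at 42.1%.

    starting material + partner ⇌ target (K = 157 L mol⁻¹, k = 0.571 L mol⁻¹ h⁻¹)
    starting material → side product A (k = 0.115 h⁻¹)
    2 starting material → side product B (k = 4.32 L mol⁻¹ h⁻¹)
    partner → decomposed reagent (k = 0.0990 h⁻¹)

In this flask, target over side product A is 0.992. At 2.52 h in this flask, the loss of starting material to side product A runs at 1.1 times the forward making of target. With g, the neighbour at 0.085 M, same equivalents and time, should show r = 1.64; it holds 29.4% target and 17.2% side product A, a ratio of 1.71.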